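The amber run had made 14.4 mM of product at 2.00 h and the teal run 26.2 mM at 120 min, and I read both through the partner left, not the product made.

| setting | amber | teal | east | north |
|---|---|---|---|---|
| starting material | 0.045 M | 0.064 M | 0.050 M | 0.10 M |
| partner | 0.050 M | 0.050 M | 0.0500 M | 0.0500 M |
| protic impurity | 2.5 mM | 2.5 mM | 2.50 mM | 2.50 mM |
| initiator | 0.25 mM | 0.25 mM | 0.25 mM | 0.25 mM |
| temperature | 45 °C | 56 °C | 60 °C | 40 °C |
| remark | run made earlier | run made earlier |  |  |
| time |  |  | 2.0 h | 2.0 h |

- amber (time / h: product / %): 0.333: 11; 0.667: 20; 1.00: 24; 2.00: 32; 4.00: 42
- teal (time / min: product / %): 10.0: 8; 30.0: 24; 60.0: 33; 80.0: 39; 120: 41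

(readings scatter by 1.5 percentage points)

- which of the two ends with the higher amount of product, in percent of the starting material charged ("neither" if they lie within 2 percentage points) (east / north / neither)
- product at the end, in percent of the starting material charged, east
- product at the end, in percent of the starting material charged, north

Amber and teal each charged c(partner) 0.050 M and c(protic impurity) 2.5 mM. Counting one partner lost per impurity, I took a usable partner of 47.5 mM. My measure was the partner log-left: ln of usable partner over usable partner minus product. In amber at 2.00 h it was 0.361, and in teal at 120 min it was 0.804.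

The time per unit of log-left, read with the scatter of the readings, formed a ladder. The ladder began at teal's opening, 1.28 h over the first 30.0 min. Next came amber's opening, 3.18 h over the first 0.667 h. Then came teal's late stretch, 4.63 h, from 60.0 min to 120 min. Slowest was amber's late stretch, 13.7 h, from 2.00 h to 4.00 h.

So by 2.0 h teal and amber had each left their opening rung. I paired east, at 60 °C, with teal at 56 °C, and north, at 40 °C, with amber at 45 °C. I kept each partner's log-left and, as my own assumption, used the charge of starting material as a divisor. That gave east 52.5 % and north 14.4 %.

The forecast gave 47 % for east and 16 % for north, with east ahead: “East clearly leads in percent.” My east stood 5.5 percentage points above it.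

East gave 54.5 % and north 15.8 %, so east ended higher.

    2 second chain carrier → ended chains A (k = 5.00 × 10⁶ /M/s, Ea = 26.0 kJ/mol)
    starting material + second chain carrier → released group + first chain carrier (k = 3.40 × 10⁵ /M/min, Ea = 34.0 kJ/mol)
    starting material + initiating radical → capped initiator + first chain carrier (k = 1.00 × 10⁵ /M/s, Ea = 32.0 kJ/mol)
    partner + first chain carrier ⇌ product + second chain carrier (K = 0.390, k = 12000 /M/s, Ea = 36.0 kJ/mol, ΔH = 31.0 kJ/mol)
    initiator → 2 initiating radical (k = 0.00900 /min, Ea = 95.0 kJ/mol)
    partner + protic impurity → quenched reagent (k = 1.40 /M/min, Ea = 65.0 kJ/mol)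
    2 first chain carrier → ended chains B (k = 1.40 × 10⁷ /M/s, Ea = 22.0 kJ/mol)
    (constants at 60 °C)

Read back, north's log-left was 0.405 against amber's 0.361. Part of north's low figure, the largest single effect among those tried, is the loss of first chain carrier to ended chains B: with that step taken away, north gives 48.2 %, not 15.8 %. The neighbour, east repeated at 45 °C, shares amber's temperature; amber's log-left gave it 28.8 %, and the neighbour gave 31.3 %.

All runs were computed for an exercise; noise was put on by code.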